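**Plan**
1. The pyranone ring of the chromone is cut at O1–C2 and C2–C3 (aryl ester acyl shift, then cyclodehydration), giving a ring A acetophenone and a ring B benzoic acid.
2. Ring B is cut at C1'–C6' and at the ester C–O bond. Its pattern (carboxyl carbon on C1', oxygens on C2' and C4', pyronylmethyl on C6') is that of a folded 3,5,7-triketo ester, which is the alcohol adduct of an acylketene stored in a diketo-dioxinone.
3. The chain is cut at the carbon between its two ketones: a dioxinone β-keto allyl ester is C-acylated by a pyronylacetyl chloride and then decarboxylated. The 2-pyrone ring and the dioxinone are bought intact.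
4. Forward order: chain joined (steps 1–6), ring B closed (step 7), acid unmasked and esterified with ring A (steps 8–11), pyranone ring closed (step 12), benzyl ethers removed (step 13).
5. Stereochemistry: the target has no stereocentre and no stereogenic double bond, so nothing has to be set.

Key step: step 7

Remark: poly-β-carbonyl compounds are drawn as keto tautomers although they should be largely enolised, so the sp3 carbons of the acylated keto ester and of the cyclic aldol carry no assigned configuration.
Remark: the ketene is quenched with allyl alcohol because a benzoate with two ortho substituents cannot be saponified without opening the pyrone, whereas an allyl ester is cleaved at the allyl carbon; the pyrone hydroxyl is masked as its allyl ether only until the chain is complete.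

Step 1
Reactants: 1 4-hydroxy-6-methyl-2H-pyran-2-one
Product: 2 6-methyl-4-(prop-2-en-1-yloxy)-2H-pyran-2-one
Conditions: allyl bromide, K2CO3, acetone, reflux
Reagents that add atoms: allyl bromide, C=CCBr
Why: Williamson etherification of the acidic vinylogous acid should give mainly the 4-O-allyl ether, at a temperature far below that of a Claisen rearrangement of the product.

Step 2
Reactants: 2 6-methyl-4-(prop-2-en-1-yloxy)-2H-pyran-2-one
Product: 3 [2-oxo-4-(prop-2-en-1-yloxy)-2H-pyran-6-yl]acetic acid
Conditions: LiN(i-Pr)2, THF, −78 °C; cannulate into CO2-saturated THF, −78 → 0 °C; 1 M HCl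
Reagents that add atoms: carbon dioxide, O=C=O
Why: Deprotonation of the vinylogous methyl group of 4-alkoxy-6-methyl-2-pyrones by a lithium amide is well known, and inverse addition into excess CO2 should carboxylate the anion before the more acidic product can protonate it (enolate carboxylation).

Step 3
Reactants: 4 2,2-dimethyl-1,3-dioxane-4,6-dione (Meldrum's acid); 5 prop-2-en-1-ol (allyl alcohol)
Product: 6 3-oxo-3-(prop-2-en-1-yloxy)propanoic acid (allyl hydrogen malonate)
Conditions: PhMe, 100 °C
Reagents that add atoms: none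
Why: Alcoholysis of Meldrum's acid opens the cyclic acylal with loss of acetone and leaves the malonic half ester.

Step 4
Reactants: 6 allyl hydrogen malonate; 7 2,2,6-trimethyl-4H-1,3-dioxin-4-one
Product: 9 prop-2-en-1-yl 4-(2,2-dimethyl-4-oxo-4H-1,3-dioxin-6-yl)-3-oxobutanoate, via allyl malonyl chloride 8 (not isolated)
Conditions: 6, (COCl)2, DMF (cat.), CH2Cl2, 0 °C → rt, evaporate; 7 (2 equiv), LiN(SiMe3)2 (2.1 equiv), THF, −78 °C, then 8; aq. NH4Cl
Reagents that add atoms: oxalyl chloride, ClC(=O)C(=O)Cl (its chlorine stays in 8 only)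
Why: Vinylogous Claisen-type C-acylation, in which the lithium dienolate of the dioxinone reacts at its methyl-derived γ-carbon with the acid chloride while the second equivalent of dienolate takes up the acidic proton of the β-keto ester formed.

Step 5
Reactants: 9 prop-2-en-1-yl 4-(2,2-dimethyl-4-oxo-4H-1,3-dioxin-6-yl)-3-oxobutanoate; 3 [2-oxo-4-(prop-2-en-1-yloxy)-2H-pyran-6-yl]acetic acid
Product: 11 prop-2-en-1-yl 2-[(2,2-dimethyl-4-oxo-4H-1,3-dioxin-6-yl)acetyl]-3-oxo-4-[2-oxo-4-(prop-2-en-1-yloxy)-2H-pyran-6-yl]butanoate, via pyronylacetyl chloride 10 (not isolated)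
Conditions: 3, (COCl)2, DMF (cat.), CH2Cl2, 0 °C, evaporate; 9, MgCl2, pyridine, CH2Cl2, 0 °C, then 10, 0 °C → rt; 1 M HCl
Reagents that add atoms: oxalyl chloride, ClC(=O)C(=O)Cl (its chlorine stays in 10 only)
Why: Magnesium-mediated soft-enolisation C-acylation of a β-keto ester, in which the MgCl2 chelate is acylated at its central carbon under pyridine, so the CH-acidic pyronylacetyl donor (or the ketene it may form) still transfers its acyl group instead of merely being deprotonated as it would be by a lithium dianion.

Step 6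
Reactants: 11 the doubly allylated acyl keto ester
Product: 12 6-[5-(4-hydroxy-2-oxo-2H-pyran-6-yl)-2,4-dioxopentyl]-2,2-dimethyl-4H-1,3-dioxin-4-one
Conditions: Pd(PPh3)4 (5 mol %), morpholine, THF, 0 °C → rt; 1 M HCl
Reagents that add atoms: none
Why: Tsuji–Trost deallylation, in which zerovalent palladium ionises both the allyl ester and the allyl ether of the pyrone (a vinylogous ester), morpholine takes up the allyl groups and the resulting β,β'-diketo acid loses CO2 at room temperature, where the dioxinone stays intact.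

Step 7
Reactants: 12 6-[5-(4-hydroxy-2-oxo-2H-pyran-6-yl)-2,4-dioxopentyl]-2,2-dimethyl-4H-1,3-dioxin-4-one; 5 prop-2-en-1-ol
Product: 16 prop-2-en-1-yl 2,4-dihydroxy-6-[(4-hydroxy-2-oxo-2H-pyran-6-yl)methyl]benzoate, via acylketene 13 (not isolated), via triketo allyl ester 14 (not isolated), via cyclic aldol 15 (not isolated)
Conditions: 5 (excess), PhMe, 105 °C; then Cs2CO3, 5/THF, rt; then HCl (1,4-dioxane), rt
Reagents that add atoms: none
Why: Above about 100 °C the dioxinone should undergo retro-[4+2] loss of acetone to acylketene 13, which the excess allyl alcohol captures as the 3,5,7-triketo ester 14 before the chain enols or the pyrone hydroxyl can add to it; the closest known reaction type is the thermolysis of diketo-dioxinones in the presence of an alcohol followed by aldol aromatisation to resorcylate esters. Under Cs2CO3 the ester-flanked methylene C2 adds to the C7 ketone in a 6-(enolendo)-exo-trig aldol, which forms the C1'–C6' bond and ring B as aldol 15. HCl then eliminates water and the two ring ketones enolise, so that the C2' and C4' hydroxyls are simply the C3 and C5 oxygens of the chain. No stereocentre remains, because both sp3 centres of 15 are lost on aromatisation. The selectivity needed is closure from C2 onto C7 rather than from the pyronyl methylene C8 onto C3, and it rests on the free 4-hydroxypyrone, which is an oxyanion under the base and so makes C8 far less acidic than C2. Allyl alcohol serves both as ketene trap and as protic cosolvent of the base step, so that ester exchange is degenerate and the ester can later be cleaved at the allyl carbon.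

Step 8
Reactants: 16 prop-2-en-1-yl 2,4-dihydroxy-6-[(4-hydroxy-2-oxo-2H-pyran-6-yl)methyl]benzoate
Product: 17 prop-2-en-1-yl 2,4-bis(benzyloxy)-6-{[4-(benzyloxy)-2-oxo-2H-pyran-6-yl]methyl}benzoate
Conditions: BnBr, K2CO3, DMF, 50 °C
Reagents that add atoms: benzyl bromide, BrCc1ccccc1
Why: Williamson benzylation of the two phenols and the pyrone hydroxyl under a base too weak to deprotonate the diarylmethane-type CH2, the benzyl group on the C2 oxygen later fixing the direction of chromone closure.

Step 9
Reactants: 17 the tribenzylated allyl ester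
Product: 18 2,4-bis(benzyloxy)-6-{[4-(benzyloxy)-2-oxo-2H-pyran-6-yl]methyl}benzoic acid
Conditions: Pd(PPh3)4 (5 mol %), morpholine, THF, rt; 1 M HCl
Reagents that add atoms: none
Why: Tsuji–Trost deallylation cleaves the ester at the allyl carbon and is therefore indifferent to the two ortho substituents that would block saponification, while benzyl ethers and pyrone are not touched.

Step 10
Reactants: 19 1-(2,4-dihydroxy-6-methylphenyl)ethanone
Product: 20 1-[4-(benzyloxy)-2-hydroxy-6-methylphenyl]ethanone
Conditions: BnBr (1.05 equiv), K2CO3, acetone, reflux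
Reagents that add atoms: benzyl bromide, BrCc1ccccc1
Why: Selective Williamson etherification, since the 2-hydroxyl is held in a hydrogen bond to the acetyl group and one equivalent of benzyl bromide should alkylate only the 4-hydroxyl.

Step 11
Reactants: 18 the ring B benzoic acid; 20 1-[4-(benzyloxy)-2-hydroxy-6-methylphenyl]ethanone
Product: 22 2-acetyl-5-(benzyloxy)-3-methylphenyl 2,4-bis(benzyloxy)-6-{[4-(benzyloxy)-2-oxo-2H-pyran-6-yl]methyl}benzoate, via aroyl chloride 21 (not isolated)
Conditions: 18, (COCl)2, DMF (cat.), CH2Cl2, 0 °C → rt, evaporate; then 20, pyridine, DMAP (cat.), CH2Cl2, 0 °C → rt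
Reagents that add atoms: oxalyl chloride, ClC(=O)C(=O)Cl (its chlorine stays in 21 only)
Why: Acid chloride formation followed by DMAP-catalysed O-acylation of the phenol is the standard entry to a Baker–Venkataraman substrate and tolerates a doubly ortho-substituted aroyl group.

Step 12
Reactants: 22 the aryl ester
Product: 24 7-(benzyloxy)-2-(2,4-bis(benzyloxy)-6-{[4-(benzyloxy)-2-oxo-2H-pyran-6-yl]methyl}phenyl)-5-methyl-4H-chromen-4-one, via 1,3-diketone 23 (not isolated)
Conditions: LiN(SiMe3)2 (3.5 equiv), THF, −20 °C → rt; 1 M HCl; then TsOH·H2O (cat.), PhMe, 80 °C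
Reagents that add atoms: none
Why: Baker–Venkataraman rearrangement, in which the ketone enolate attacks the neighbouring aryl ester through a six-membered transition state (intramolecular Claisen condensation) and so moves the hindered aroyl group to carbon, after which acid closes the pyranone by attack of the only free phenol on the aryl ketone with loss of water.

Step 13
Reactants: 24 the tetrabenzyl chromone
Product: 25 7-hydroxy-2-{2,4-dihydroxy-6-[(4-hydroxy-2-oxo-2H-pyran-6-yl)methyl]phenyl}-5-methyl-4H-chromen-4-one (CNP0309284.0)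
Conditions: BCl3, C6HMe5, CH2Cl2, −78 → 0 °C; MeOH, then H2O
Reagents that add atoms: none
Why: Lewis acid debenzylation with pentamethylbenzene as benzyl cation trap should cleave all four benzyl ethers at low temperature without reducing the chromone or pyrone double bonds and without C-benzylation of the electron-rich rings.

**Compound list**
1 | 4-hydroxy-6-methyl-2H-pyran-2-one | Cc1cc(O)cc(=O)o1 | starting material
2 | 6-methyl-4-(prop-2-en-1-yloxy)-2H-pyran-2-one | Cc1cc(OCC=C)cc(=O)o1 | intermediate
3 | [2-oxo-4-(prop-2-en-1-yloxy)-2H-pyran-6-yl]acetic acid | OC(=O)Cc1cc(OCC=C)cc(=O)o1 | intermediate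
4 | 2,2-dimethyl-1,3-dioxane-4,6-dione (Meldrum's acid) | CC1(C)OC(=O)CC(=O)O1 | starting material
5 | prop-2-en-1-ol (allyl alcohol) | OCC=C | starting material
6 | 3-oxo-3-(prop-2-en-1-yloxy)propanoic acid | OC(=O)CC(=O)OCC=C | intermediate
7 | 2,2,6-trimethyl-4H-1,3-dioxin-4-one | CC1=CC(=O)OC(C)(C)O1 | starting material
8 | prop-2-en-1-yl 3-chloro-3-oxopropanoate | ClC(=O)CC(=O)OCC=C | intermediate (not isolated)
9 | prop-2-en-1-yl 4-(2,2-dimethyl-4-oxo-4H-1,3-dioxin-6-yl)-3-oxobutanoate | CC1(C)OC(CC(=O)CC(=O)OCC=C)=CC(=O)O1 | intermediate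
10 | [2-oxo-4-(prop-2-en-1-yloxy)-2H-pyran-6-yl]acetyl chloride | ClC(=O)Cc1cc(OCC=C)cc(=O)o1 | intermediate (not isolated)
11 | prop-2-en-1-yl 2-[(2,2-dimethyl-4-oxo-4H-1,3-dioxin-6-yl)acetyl]-3-oxo-4-[2-oxo-4-(prop-2-en-1-yloxy)-2H-pyran-6-yl]butanoate (racemic, enolised) | CC1(C)OC(CC(=O)C(C(=O)OCC=C)C(=O)Cc2cc(OCC=C)cc(=O)o2)=CC(=O)O1 | intermediate
12 | 6-[5-(4-hydroxy-2-oxo-2H-pyran-6-yl)-2,4-dioxopentyl]-2,2-dimethyl-4H-1,3-dioxin-4-one | CC1(C)OC(CC(=O)CC(=O)Cc2cc(O)cc(=O)o2)=CC(=O)O1 | intermediate
13 | 8-(4-hydroxy-2-oxo-2H-pyran-6-yl)-3,5,7-trioxooct-1-en-1-one (acylketene) | O=C=CC(=O)CC(=O)CC(=O)Cc1cc(O)cc(=O)o1 | intermediate (not isolated)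
14 | prop-2-en-1-yl 8-(4-hydroxy-2-oxo-2H-pyran-6-yl)-3,5,7-trioxooctanoate | C=CCOC(=O)CC(=O)CC(=O)CC(=O)Cc1cc(O)cc(=O)o1 | intermediate (not isolated)
15 | prop-2-en-1-yl 2-hydroxy-2-[(4-hydroxy-2-oxo-2H-pyran-6-yl)methyl]-4,6-dioxocyclohexane-1-carboxylate (mixture of stereoisomers) | C=CCOC(=O)C1C(=O)CC(=O)CC1(O)Cc1cc(O)cc(=O)o1 | intermediate (not isolated)
16 | prop-2-en-1-yl 2,4-dihydroxy-6-[(4-hydroxy-2-oxo-2H-pyran-6-yl)methyl]benzoate | C=CCOC(=O)c1c(O)cc(O)cc1Cc1cc(O)cc(=O)o1 | intermediate
17 | prop-2-en-1-yl 2,4-bis(benzyloxy)-6-{[4-(benzyloxy)-2-oxo-2H-pyran-6-yl]methyl}benzoate | C=CCOC(=O)c1c(OCc2ccccc2)cc(OCc2ccccc2)cc1Cc1cc(OCc2ccccc2)cc(=O)o1 | intermediate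
18 | 2,4-bis(benzyloxy)-6-{[4-(benzyloxy)-2-oxo-2H-pyran-6-yl]methyl}benzoic acid | OC(=O)c1c(OCc2ccccc2)cc(OCc2ccccc2)cc1Cc1cc(OCc2ccccc2)cc(=O)o1 | intermediate
19 | 1-(2,4-dihydroxy-6-methylphenyl)ethanone | CC(=O)c1c(C)cc(O)cc1O | starting material
20 | 1-[4-(benzyloxy)-2-hydroxy-6-methylphenyl]ethanone | CC(=O)c1c(C)cc(OCc2ccccc2)cc1O | intermediate
21 | 2,4-bis(benzyloxy)-6-{[4-(benzyloxy)-2-oxo-2H-pyran-6-yl]methyl}benzoyl chloride | ClC(=O)c1c(OCc2ccccc2)cc(OCc2ccccc2)cc1Cc1cc(OCc2ccccc2)cc(=O)o1 | intermediate (not isolated)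
22 | 2-acetyl-5-(benzyloxy)-3-methylphenyl 2,4-bis(benzyloxy)-6-{[4-(benzyloxy)-2-oxo-2H-pyran-6-yl]methyl}benzoate | CC(=O)c1c(C)cc(OCc2ccccc2)cc1OC(=O)c1c(OCc2ccccc2)cc(OCc2ccccc2)cc1Cc1cc(OCc2ccccc2)cc(=O)o1 | intermediate
23 | 1-[4-(benzyloxy)-2-hydroxy-6-methylphenyl]-3-(2,4-bis(benzyloxy)-6-{[4-(benzyloxy)-2-oxo-2H-pyran-6-yl]methyl}phenyl)propane-1,3-dione | Cc1cc(OCc2ccccc2)cc(O)c1C(=O)CC(=O)c1c(OCc2ccccc2)cc(OCc2ccccc2)cc1Cc1cc(OCc2ccccc2)cc(=O)o1 | intermediate (not isolated)
24 | 7-(benzyloxy)-2-(2,4-bis(benzyloxy)-6-{[4-(benzyloxy)-2-oxo-2H-pyran-6-yl]methyl}phenyl)-5-methyl-4H-chromen-4-one | Cc1cc(OCc2ccccc2)cc2oc(-c3c(OCc4ccccc4)cc(OCc4ccccc4)cc3Cc3cc(OCc4ccccc4)cc(=O)o3)cc(=O)c12 | intermediate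
25 | 7-hydroxy-2-{2,4-dihydroxy-6-[(4-hydroxy-2-oxo-2H-pyran-6-yl)methyl]phenyl}-5-methyl-4H-chromen-4-one | Cc1cc(O)cc2oc(-c3c(O)cc(O)cc3Cc3cc(O)cc(=O)o3)cc(=O)c12 | target

**Count**
Total steps: 13. Longest linear sequence: 10 steps (1, 2, 5, 6, 7, 8, 9, 11, 12, 13; the branch through steps 3 and 4 is equally long).

**Steps most likely to fail**

Step 7. The acylketene may be captured by the pyrone hydroxyl or by a chain enol (lactonisation to a second pyrone) instead of by the alcohol, or the aldol may start from the wrong methylene. The fallback sets out from 12 and avoids the ketene altogether. Treating 12 with Et3N in CH2Cl2 at room temperature should let the intact dioxinone act as the nucleophile through its dienolate, whose ring carbon next to the carbonyl adds to the remote ketone; the alternative closure is then impossible because the dioxinone carbon is no ketone. Aromatisation should give the acetonide-protected resorcylate 7-hydroxy-5-[(4-hydroxy-2-oxo-2H-pyran-6-yl)methyl]-2,2-dimethyl-4H-1,3-benzodioxin-4-one F1. Opening of F1 with allyl alcohol and Cs2CO3 (transesterification with loss of acetone) comes back to the route at 16.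

Step 5. The acid chloride may be consumed by ketene formation and self-condensation, or O-acylation of the magnesium enolate may compete, so that little C-acylated product forms. The fallback sets out from 7 and from acid chloride 10 and joins the chain by a lithium dianion Claisen condensation instead. The dienolate of 7 (LiN(SiMe3)2, THF, −78 °C) would be acetylated with acetyl chloride to 2,2-dimethyl-6-(2-oxopropyl)-4H-1,3-dioxin-4-one F2. The dianion of F2 (LiN(i-Pr)2, 2 equiv per ketone), taken in twofold excess so that one half serves as base toward the acidic acyl donor, would be acylated at its terminal carbon by 10 to give 2,2-dimethyl-6-{2,4-dioxo-5-[2-oxo-4-(prop-2-en-1-yloxy)-2H-pyran-6-yl]pentyl}-4H-1,3-dioxin-4-one F3. Pd(PPh3)4 with morpholine would then remove the pyrone allyl group and come back to the route at 12.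

Step 12. Deprotonation of the CH2 between ring B and the pyrone may deactivate the crowded ester so that the acyl shift stalls, or the ester may be cleaved instead of rearranged. The fallback sets out from 20 and from aroyl chloride 21 (made from 18 as in step 11) and forms the carbon–carbon bond intermolecularly. The lithium dianion of 20 (LiN(SiMe3)2, 3 equiv, THF, −78 °C) would be C-aroylated directly by 21 to diketone 23, which is cyclised with TsOH as before and comes back to the route at 24. This fallback makes no compound outside the list (F0).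

**Further compounds**
F1 | step 7 | 7-hydroxy-5-[(4-hydroxy-2-oxo-2H-pyran-6-yl)methyl]-2,2-dimethyl-4H-1,3-benzodioxin-4-one | CC1(C)Oc2cc(O)cc(Cc3cc(O)cc(=O)o3)c2C(=O)O1
F2 | step 5 | 2,2-dimethyl-6-(2-oxopropyl)-4H-1,3-dioxin-4-one | CC(=O)CC1=CC(=O)OC(C)(C)O1
F3 | step 5 | 2,2-dimethyl-6-{2,4-dioxo-5-[2-oxo-4-(prop-2-en-1-yloxy)-2H-pyran-6-yl]pentyl}-4H-1,3-dioxin-4-one | CC1(C)OC(CC(=O)CC(=O)Cc2cc(OCC=C)cc(=O)o2)=CC(=O)O1
F0 | step 12 | none | none
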